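**Plan**
Numbering: C1 quaternary carbinol, C7 its CH2OBz carbon, C2 CHOH, C3 CHOBz, C4 allylic CHOH, C5=C6 the ring alkene; β is the face of the three free hydroxyls.
Enabling feature: with C4 as a ketone, the six-membered ring contains a β-hydroxy ketone (C2–OH/C4=O) whose only acidic C–H is at C3, because C1 is quaternary and C5 is vinylic. C1 carries O, C7H2O and C2, so it is the central carbon of a 2-substituted glycerol.
Retrosynthetic cuts, in order: C4 carbinol to enone; ring bond C2–C3 (aldol); C5=C6 to an alkyne; C4–C5 and C1–C6 (two acetylide additions); the O–benzoyl bond at C7 (desymmetrisation).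
Forward order: C6–C1 is joined, the triol is desymmetrised, and C5–C4 is joined. Both carbinols are oxidised while the chain is still a linear alkyne, the alkyne is bent to the Z alkene, and the only ring closes last at C2–C3.
Stereochemistry: C1 comes from the CuCl2/bis(oxazoline) monobenzoylation, C2 and C3 are relayed from C1 in the magnesium aldol, and C4 comes from axial hydride delivery in the Luche reduction.

Key step: step 11

Assumption: the (R,R)-ligand is taken to acylate the pro-R CH2OH arm in step 3. If the sense of induction is opposite, the (S,S)-ligand is used and nothing else changes.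

**Route**

Step 1
Reactants: 1 2,2-dimethyl-1,3-dioxan-5-one; 2 ethynyltrimethylsilane
Product: 4 2,2-dimethyl-5-[(trimethylsilyl)ethynyl]-1,3-dioxan-5-ol, via lithium (trimethylsilyl)acetylide 3 (not isolated)
Conditions: n-BuLi, THF, −78 °C; then 1, −78 °C; sat. aq NH4Cl
Reagents that add atoms: none
Why: 1,2-addition of a lithium acetylide to a ketone forms C1–C6, and the product is achiral (a mirror plane passes through C1), so no stereochemical issue arises.

Step 2
Reactants: 4 2,2-dimethyl-5-[(trimethylsilyl)ethynyl]-1,3-dioxan-5-ol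
Product: 5 2-[(trimethylsilyl)ethynyl]propane-1,2,3-triol
Conditions: AcOH–H2O (4:1), rt to 40 °C; evaporation with toluene
Reagents that add atoms: none
Why: acid-catalysed acetal hydrolysis frees the prochiral 2-alkynylglycerol, while the C-silyl cap survives dilute acid and is kept because it will shield the alkyne from Glaser coupling and C-benzoylation in the copper step.

Step 3
Reactants: 5 2-[(trimethylsilyl)ethynyl]propane-1,2,3-triol; 6 benzoyl chloride
Product: 7 (2R)-2-hydroxy-2-(hydroxymethyl)-4-(trimethylsilyl)but-3-yn-1-yl benzoate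
Conditions: CuCl2 (10 mol %), (R,R)-Ph-BOX [2,2'-(propane-2,2-diyl)bis((4R)-4-phenyl-4,5-dihydrooxazole)] (10 mol %), BzCl (1.05 equiv), Et3N (1.1 equiv), THF, 0 °C to rt
Reagents that add atoms: benzoyl chloride 6, O=C(Cl)c1ccccc1
Why: in this catalytic desymmetrising monobenzoylation of a 2-substituted glycerol, divalent copper in the twofold-symmetric bis(oxazoline) pocket binds the tertiary hydroxyl and one enantiotopic CH2OH as a 1,2-diol chelate, and only that activated hydroxyl (the pro-R arm) is acylated, which sets C1 and installs the final C7 benzoate in one operation.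

Step 4
Reactants: 7 (2R)-2-hydroxy-2-(hydroxymethyl)-4-(trimethylsilyl)but-3-yn-1-yl benzoate
Product: 8 (2S)-2-(triethylsilyloxy)-2-[(triethylsilyloxy)methyl]-4-(trimethylsilyl)but-3-yn-1-yl benzoate
Conditions: Et3SiOTf (2.5 equiv), 2,6-lutidine, CH2Cl2, −78 to 0 °C
Reagents that add atoms: triethylsilyl trifluoromethanesulfonate, CC[Si](CC)(CC)OS(=O)(=O)C(F)(F)F
Why: silyl triflate silylation covers the primary and the hindered tertiary hydroxyl together under a non-nucleophilic base, and it is run on fresh 7 because a benzoyl shift between the two CH2O arms would racemise C1.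

Step 5
Reactants: 8 (2S)-2-(triethylsilyloxy)-2-[(triethylsilyloxy)methyl]-4-(trimethylsilyl)but-3-yn-1-yl benzoate
Product: 9 (2S)-2-(triethylsilyloxy)-2-[(triethylsilyloxy)methyl]but-3-yn-1-yl benzoate
Conditions: AgNO3 (10 mol %), CH2Cl2–MeOH–H2O (7:4:1), rt, dark
Reagents that add atoms: none
Why: silver-catalysed protiodesilylation of an alkynylsilane is specific for the C(sp)–Si bond at neutral pH, so the O-silyl ethers and the benzoate remain, and it is placed after step 4 because silver could otherwise drive a free hydroxyl into 5-endo cyclisation onto the alkyne.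

Step 6
Reactants: 10 allyl benzoate
Product: 12 2-oxoethyl benzoate, via secondary ozonide 11 (not isolated)
Conditions: O3, CH2Cl2, −78 °C; then Me2S, −78 °C to rt
Reagents that add atoms: ozone, [O-][O+]=O
Why: ozonolysis with reductive work-up cleaves the terminal alkene to the C3–C4 aldehyde with the C3 benzoate already in place.

Step 7
Reactants: 9 (2S)-2-(triethylsilyloxy)-2-[(triethylsilyloxy)methyl]but-3-yn-1-yl benzoate; 12 2-oxoethyl benzoate
Product: 14 (2S,5RS)-5-hydroxy-2-(triethylsilyloxy)-2-[(triethylsilyloxy)methyl]hex-3-yne-1,6-diyl dibenzoate (C4 epimers), via lithium acetylide 13 (not isolated)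
Conditions: LiN(iPr)2 (LDA, 1.05 equiv), THF, −78 °C; then 12, −78 °C; AcOH in THF at −78 °C
Reagents that add atoms: none
Why: lithium acetylide addition to an aldehyde forms C4–C5, the hindered amide base spares the benzoates at −78 °C, the cold acidic quench forestalls O3-to-O4 benzoyl migration, and the new C4 carbinol is left as an epimer mixture because step 9 erases it.

Step 8
Reactants: 14 (2S,5RS)-5-hydroxy-2-(triethylsilyloxy)-2-[(triethylsilyloxy)methyl]hex-3-yne-1,6-diyl dibenzoate
Product: 15 (2R,5RS)-5-hydroxy-2-(hydroxymethyl)-2-(triethylsilyloxy)hex-3-yne-1,6-diyl dibenzoate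
Conditions: PPTS (cat.), MeOH–CH2Cl2, 0 °C
Reagents that add atoms: none
Why: acid-catalysed methanolysis discriminates silyl ethers by hindrance, so the primary C2 ether is cleaved and the tertiary C1 ether stays, and the mildly acidic medium avoids the base-induced C7-to-C2 benzoyl shift that would erode the enantiomeric purity.

Step 9
Reactants: 15 (2R,5RS)-5-hydroxy-2-(hydroxymethyl)-2-(triethylsilyloxy)hex-3-yne-1,6-diyl dibenzoate
Product: 16 (2S)-2-formyl-5-oxo-2-(triethylsilyloxy)hex-3-yne-1,6-diyl dibenzoate
Conditions: Dess–Martin periodinane (3 equiv), CH2Cl2, 0 °C to rt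
Reagents that add atoms: none
Why: Dess–Martin oxidation converts both carbinols at the alkyne stage, where the linear C5≡C6 spacer keeps O2 and C4 apart, so no lactol can form and be over-oxidised to a lactone as it would from the corresponding (Z)-alkene diol.

Step 10
Reactants: 16 (2S)-2-formyl-5-oxo-2-(triethylsilyloxy)hex-3-yne-1,6-diyl dibenzoate
Product: 17 (2S,3Z)-2-formyl-5-oxo-2-(triethylsilyloxy)hex-3-ene-1,6-diyl dibenzoate
Conditions: H2 (1 atm), Pd/CaCO3 poisoned with Pb(OAc)2, quinoline, EtOAc, 0 °C; stopped after one equivalent of H2; filtered and used at once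
Reagents that add atoms: none
Why: Lindlar-type syn semihydrogenation on poisoned palladium gives the (Z)-enone with aldehyde and benzoates untouched, and quinoline together with the stop at one equivalent of H2 limits over-reduction and Z-to-E drift.

Step 11
Reactants: 17 (2S,3Z)-2-formyl-5-oxo-2-(triethylsilyloxy)hex-3-ene-1,6-diyl dibenzoate
Product: 19 [(1S,5S,6S)-5-(benzoyloxy)-6-hydroxy-4-oxo-1-(triethylsilyloxy)cyclohex-2-en-1-yl]methyl benzoate, via bromomagnesium enolate 18 (not isolated)
Conditions: MgBr2·OEt2 (2.5 equiv), iPr2NEt (1.5 equiv), CH2Cl2 (0.01 M), −78 to −20 °C; sat. aq NH4Cl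
Reagents that add atoms: none
Why: MgBr2 binds the C4 carbonyl together with the C3 benzoate and so acidifies the only enolisable position of 17 (C3; C1 is quaternary, C5 vinylic and the aldehyde has no α-hydrogen), iPr2NEt removes that proton, and the chelated (Z)-enolate 18 adds through C3 to the magnesium-activated C2 aldehyde, forming C2–C3. The closest known reaction types are the magnesium halide/tertiary amine soft-enolisation aldol and the cycloaldolisation of 1,5-keto aldehydes to gabosine-type cyclohexenones. The cyclohexenone ring closes in the 6-(enolendo)-exo-trig mode, which is within reach only because the Z C5=C6 bond already holds C2 over C3. C2 is set by chelation control: a second magnesium bridges the aldehyde oxygen and the C1 oxygen (a triethylsilyl ether, unlike bulkier silyl ethers, still binds magnesium), so the enolate, tethered through C6, can reach only the carbonyl face that leaves C2–OH cis to C1–O, that is β. C3 is set by the enolate geometry, which keeps the benzoate outside the closing ring and hence pseudo-equatorial and trans to C2–OH (α), and since C3 stays epimerisable and the addition reversible, any leakage should drain to this same isomer, the half-chair with C7, O2 and O3 pseudo-equatorial and only C1–OSiEt3 pseudo-axial. The step needs closure to outrun dehydration across C2–C3, benzoyl migration to O2 and Z-to-E isomerisation, which the low temperature, the non-nucleophilic base, the weakly basic magnesium alkoxide and high dilution are chosen to secure.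

Step 12
Reactants: 19 [(1S,5S,6S)-5-(benzoyloxy)-6-hydroxy-4-oxo-1-(triethylsilyloxy)cyclohex-2-en-1-yl]methyl benzoate
Product: 20 [(1S,4S,5R,6S)-5-(benzoyloxy)-4,6-dihydroxy-1-(triethylsilyloxy)cyclohex-2-en-1-yl]methyl benzoate
Conditions: NaBH4, CeCl3·7H2O, MeOH, −78 °C; AcOH quench
Reagents that add atoms: none
Why: in the Luche 1,2-reduction the hard cerium-modified borohydride should attack C4 along the axial trajectory on the α face, where only the axial C2–H stands, giving the pseudo-equatorial 4β-alcohol trans to the C3 benzoate without conjugate reduction or ester loss at −78 °C.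

Step 13
Reactants: 20 [(1S,4S,5R,6S)-5-(benzoyloxy)-4,6-dihydroxy-1-(triethylsilyloxy)cyclohex-2-en-1-yl]methyl benzoate
Product: 21 [(1S,4S,5R,6S)-5-(benzoyloxy)-1,4,6-trihydroxycyclohex-2-en-1-yl]methyl benzoate (1α-benzoyloxymethyl-3α-benzoyloxycyclohex-5-ene-1β,2β,4β-triol)
Conditions: HF·pyridine, pyridine, THF, 0 °C to rt
Reagents that add atoms: none
Why: fluoride-mediated desilylation in a slightly acidic buffer removes the tertiary triethylsilyl ether without generating the alkoxides that would move the benzoates.

**Compound list**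
1 | 2,2-dimethyl-1,3-dioxan-5-one | CC1(C)OCC(=O)CO1 | starting material
2 | ethynyltrimethylsilane | C#C[Si](C)(C)C | starting material
3 | lithium (trimethylsilyl)acetylide | [Li]C#C[Si](C)(C)C | intermediate
4 | 2,2-dimethyl-5-[(trimethylsilyl)ethynyl]-1,3-dioxan-5-ol | CC1(C)OCC(O)(C#C[Si](C)(C)C)CO1 | intermediate
5 | 2-[(trimethylsilyl)ethynyl]propane-1,2,3-triol | OCC(O)(CO)C#C[Si](C)(C)C | intermediate
6 | benzoyl chloride | O=C(Cl)c1ccccc1 | starting material
7 | (2R)-2-hydroxy-2-(hydroxymethyl)-4-(trimethylsilyl)but-3-yn-1-yl benzoate | OC[C@@](O)(COC(=O)c1ccccc1)C#C[Si](C)(C)C | intermediate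
8 | (2S)-2-(triethylsilyloxy)-2-[(triethylsilyloxy)methyl]-4-(trimethylsilyl)but-3-yn-1-yl benzoate | CC[Si](CC)(CC)OC[C@@](O[Si](CC)(CC)CC)(COC(=O)c1ccccc1)C#C[Si](C)(C)C | intermediate
9 | (2S)-2-(triethylsilyloxy)-2-[(triethylsilyloxy)methyl]but-3-yn-1-yl benzoate | CC[Si](CC)(CC)OC[C@@](O[Si](CC)(CC)CC)(COC(=O)c1ccccc1)C#C | intermediate
10 | allyl benzoate | C=CCOC(=O)c1ccccc1 | starting material
11 | (1,2,4-trioxolan-3-yl)methyl benzoate (secondary ozonide) | O=C(OCC1OCOO1)c1ccccc1 | intermediate
12 | 2-oxoethyl benzoate | O=CCOC(=O)c1ccccc1 | intermediate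
13 | lithium acetylide of 9 | CC[Si](CC)(CC)OC[C@@](O[Si](CC)(CC)CC)(COC(=O)c1ccccc1)C#C[Li] | intermediate
14 | (2S,5RS)-5-hydroxy-2-(triethylsilyloxy)-2-[(triethylsilyloxy)methyl]hex-3-yne-1,6-diyl dibenzoate (C4 epimers) | CC[Si](CC)(CC)OC[C@@](O[Si](CC)(CC)CC)(COC(=O)c1ccccc1)C#CC(O)COC(=O)c1ccccc1 | intermediate
15 | (2R,5RS)-5-hydroxy-2-(hydroxymethyl)-2-(triethylsilyloxy)hex-3-yne-1,6-diyl dibenzoate (C4 epimers) | OC[C@@](O[Si](CC)(CC)CC)(COC(=O)c1ccccc1)C#CC(O)COC(=O)c1ccccc1 | intermediate
16 | (2S)-2-formyl-5-oxo-2-(triethylsilyloxy)hex-3-yne-1,6-diyl dibenzoate | O=C[C@@](O[Si](CC)(CC)CC)(COC(=O)c1ccccc1)C#CC(=O)COC(=O)c1ccccc1 | intermediate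
17 | (2S,3Z)-2-formyl-5-oxo-2-(triethylsilyloxy)hex-3-ene-1,6-diyl dibenzoate | O=C[C@@](O[Si](CC)(CC)CC)(COC(=O)c1ccccc1)/C=C\C(=O)COC(=O)c1ccccc1 | intermediate
18 | bromomagnesium (Z)-enolate of 17 (C3=C4) | O=C[C@@](O[Si](CC)(CC)CC)(COC(=O)c1ccccc1)/C=C\C(O[Mg]Br)=C\OC(=O)c1ccccc1 | intermediate
19 | [(1S,5S,6S)-5-(benzoyloxy)-6-hydroxy-4-oxo-1-(triethylsilyloxy)cyclohex-2-en-1-yl]methyl benzoate | O=C1C=C[C@](O[Si](CC)(CC)CC)(COC(=O)c2ccccc2)[C@@H](O)[C@@H]1OC(=O)c1ccccc1 | intermediate
20 | [(1S,4S,5R,6S)-5-(benzoyloxy)-4,6-dihydroxy-1-(triethylsilyloxy)cyclohex-2-en-1-yl]methyl benzoate | O=C(OC[C@@]1(O[Si](CC)(CC)CC)C=C[C@H](O)[C@@H](OC(=O)c2ccccc2)[C@@H]1O)c1ccccc1 | intermediate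
21 | [(1S,4S,5R,6S)-5-(benzoyloxy)-1,4,6-trihydroxycyclohex-2-en-1-yl]methyl benzoate | O=C(OC[C@@]1(O)C=C[C@H](O)[C@@H](OC(=O)c2ccccc2)[C@@H]1O)c1ccccc1 | target

**Totals**
Total step count: 13.
Longest linear sequence: 12 (steps 1–5 and 7–13).

**Steps most likely to fail**

Step 11.
- What may go wrong: the flat cross-conjugated enolate may not reach the aldehyde, or the relay from C1 may be weak if attack proceeds without chelation. Closure may also be followed by loss of water across C2–C3 or by benzoyl migration to the new C2 oxygen.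
- Fallback: C2–C3 is formed intermolecularly and the ring is closed at C5=C6 by metathesis. It sets out from 9 and 12 and returns at 19.
- Semihydrogenation of 9 over Pd/CaCO3 poisoned with Pb(OAc)2 gives the vinyl compound (S)-2-(triethylsilyloxy)-2-[(triethylsilyloxy)methyl]but-3-en-1-yl benzoate F1. Swern oxidation, which converts a primary triethylsilyl ether directly and leaves the tertiary one, then gives the aldehyde (S)-2-formyl-2-(triethylsilyloxy)but-3-en-1-yl benzoate F2.
- In parallel, 12 takes up vinylmagnesium bromide to give 2-hydroxybut-3-en-1-yl benzoate F3. Dess–Martin periodinane oxidises this to the vinyl ketone 2-oxobut-3-en-1-yl benzoate F4.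
- The dibutylboron (Z)-enolate of F4 (Bu2BOTf, iPr2NEt, −78 °C) adds to F2 in a syn aldol to give (4S,5S,6S)-4-(benzoyloxy)-6-[(benzoyloxy)methyl]-5-hydroxy-6-(triethylsilyloxy)octa-1,7-dien-3-one F5. The C1/C2 sense has to be checked and any epimer removed at this stage.
- Ring-closing metathesis of F5 with the second-generation Grubbs catalyst leads back to 19.

Step 10.
- What may go wrong: the activated triple bond may be over-reduced, the Z alkene may isomerise to E on palladium, and material may be lost through hydration of the cis-disposed dicarbonyl pair.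
- Fallback: the alkyne is reduced before any carbonyl group exists. It sets out from 15 and returns at 17.
- Semihydrogenation of the propargylic diol 15 over the same poisoned palladium, the best-behaved substrate class for this reduction, gives (2R,3Z,5RS)-5-hydroxy-2-(hydroxymethyl)-2-(triethylsilyloxy)hex-3-ene-1,6-diyl dibenzoate F6.
- A Swern double oxidation ((COCl)2, DMSO, CH2Cl2, −78 °C; then Et3N, cold quench) gives 17. Both hydroxyls become alkoxysulfonium salts before the first carbonyl appears, so lactol formation is avoided.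

Step 3.
- What may go wrong: the slim alkynyl group may offer too little bias between the enantiotopic arms, a second benzoylation may occur, and the benzoyl group may scramble under Et3N.
- Fallback: C1 is set by asymmetric epoxidation instead of desymmetrisation. It sets out from 2 and returns at 7.
- Sonogashira coupling of 2 with commercial 2-bromoprop-2-en-1-ol (PdCl2(PPh3)2, CuI, Et3N) gives 2-methylidene-4-(trimethylsilyl)but-3-yn-1-ol F7.
- Sharpless asymmetric epoxidation (Ti(OiPr)4, D-(−)-diethyl tartrate, t-BuOOH, 4 Å molecular sieves, −20 °C) should give (R)-{2-[(trimethylsilyl)ethynyl]oxiran-2-yl}methanol F8. The tartrate enantiomer is the one expected from the behaviour of 2-substituted allylic alcohols.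
- Ti(OiPr)4-assisted opening of F8 by benzoic acid at the unsubstituted CH2 leaves C1 untouched and gives 7.

**Further compounds**
F1 | step 11 | (S)-2-(triethylsilyloxy)-2-[(triethylsilyloxy)methyl]but-3-en-1-yl benzoate | CC[Si](CC)(CC)OC[C@@](O[Si](CC)(CC)CC)(COC(=O)c1ccccc1)C=C
F2 | step 11 | (S)-2-formyl-2-(triethylsilyloxy)but-3-en-1-yl benzoate | O=C[C@@](O[Si](CC)(CC)CC)(COC(=O)c1ccccc1)C=C
F3 | step 11 | 2-hydroxybut-3-en-1-yl benzoate (racemic) | C=CC(O)COC(=O)c1ccccc1
F4 | step 11 | 2-oxobut-3-en-1-yl benzoate | C=CC(=O)COC(=O)c1ccccc1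
F5 | step 11 | (4S,5S,6S)-4-(benzoyloxy)-6-[(benzoyloxy)methyl]-5-hydroxy-6-(triethylsilyloxy)octa-1,7-dien-3-one | C=C[C@](O[Si](CC)(CC)CC)(COC(=O)c1ccccc1)[C@@H](O)[C@H](OC(=O)c1ccccc1)C(=O)C=C
F6 | step 10 | (2R,3Z,5RS)-5-hydroxy-2-(hydroxymethyl)-2-(triethylsilyloxy)hex-3-ene-1,6-diyl dibenzoate | OC[C@@](O[Si](CC)(CC)CC)(COC(=O)c1ccccc1)/C=C\C(O)COC(=O)c1ccccc1
F7 | step 3 | 2-methylidene-4-(trimethylsilyl)but-3-yn-1-ol | C=C(CO)C#C[Si](C)(C)C
F8 | step 3 | (R)-{2-[(trimethylsilyl)ethynyl]oxiran-2-yl}methanol | OC[C@]1(C#C[Si](C)(C)C)CO1
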